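**Plan**

1. Retrosynthesis: after removal of fifteen benzyl ethers, each 2,3-trans mesquitol unit (2-(3,4-dihydroxyphenyl)chromane-3,7,8-triol) is cut at two bonds in one operation: the biaryl bond from its C5 to ring A of catechin (C6 or C8) and the C4–C4a bond of its pyran ring C. This leaves (+)-catechin and one open-chain aryl ether, used once as its primary chloride and once as its primary bromide.
2. Enabling feature: in ring A of each mesquitol unit, C4a (carrying the C4 methylene) and C5 (carrying the biaryl bond) are neighbours, and C8a next to C4a carries the ring oxygen O1. Ring A is therefore the 1,2-adduct of a 3-alkoxyaryne (C4a≡C5): O1 steers an aryl nucleophile to C5 and tethers C4 as an electrophile for the carbanion left at C4a.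
3. Forward: a 5-bromo-6-fluoro pyrogallol monophenol (three steps from 4-fluorocatechol) is joined by Mitsunobu etherification to a 3-bromo-2-benzyloxy-1-arylpropanol made by a syn glycolate aldol reaction; a portion of the resulting bromide is converted into the chloride by halide exchange; perbenzylated (+)-catechin is brominated at C8.
4. The aryne annulation is run first at catechin C8 with the chloride (which allows Br/Li exchange by t-BuLi beside an excess of the inexpensive nucleophile, the ring closing on warming), then, after bromination of C6, at C6 with the bromide (fastest closure for the most congested carbanion). This second annulation closes the pyran ring of the C6-linked mesquitol unit, the last ring of the skeleton; global hydrogenolysis ends the route.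
5. Stereochemistry: catechin C2/C3 come from (+)-catechin. Mesquitol C2 and C3 come from the auxiliary-controlled syn aldol reaction, with C2 inverted once in the Mitsunobu step (syn aldol plus one inversion gives 2,3-trans).

Key step: step 15

Assumption: the target string fixes no configuration at the two biaryl axes, so they are left uncontrolled; hindered rotation may show as slowly interconverting rotamers.

**Route**

Step 1
Reactants: 1 4-fluorocatechol
Product: 2 1,2-bis(benzyloxy)-4-fluorobenzene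
Conditions: BnBr, K2CO3, DMF, 60 °C
Reagents that add atoms: benzyl bromide, BrCc1ccccc1
Why: Williamson O-benzylation of both phenols is standard for catechols and installs ethers that fall in the final hydrogenolysis.

Step 2
Reactants: 2 1,2-bis(benzyloxy)-4-fluorobenzene
Product: 3 1,2-bis(benzyloxy)-4-bromo-5-fluorobenzene
Conditions: NBS, MeCN, 0 °C → rt
Reagents that add atoms: N-bromosuccinimide, O=C1CCC(=O)N1Br
Why: Electrophilic aromatic bromination should go to the only free position para to a benzyloxy group (C5, ortho to fluorine), as is usual for 4-substituted catechol diethers.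

Step 3
Reactants: 3 1,2-bis(benzyloxy)-4-bromo-5-fluorobenzene
Product: 6 2,3-bis(benzyloxy)-5-bromo-6-fluorophenol, via aryllithium 4 (not isolated), via dimethyl arylboronate 5 (not isolated)
Conditions: LiN(iPr)2 (LDA), THF, −78 °C; B(OMe)3, −78 → 0 °C; AcOH, 30% aq H2O2, 0 °C → rt
Reagents that add atoms: hydrogen peroxide, OO
Why: Directed ortho-metalation by the amide base should remove the most acidic ring proton, the one flanked by fluorine and a benzyloxy group (the aryl bromide is not exchanged by the amide base and the 2-fluoroaryllithium is stable at −78 °C), and borylation–oxidation turns C–Li into C–OH.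

Step 4
Reactants: 7 (R)-4-benzyloxazolidin-2-one; 8 (benzyloxy)acetyl chloride
Product: 9 (R)-4-benzyl-3-[(benzyloxy)acetyl]oxazolidin-2-one
Conditions: Et3N, DMAP (cat.), CH2Cl2, 0 °C → rt
Reagents that add atoms: none
Why: N-acylation of the oxazolidinone with an acid chloride under amine/DMAP catalysis is the standard preparation of a glycolate imide.

Step 5
Reactants: 9 (R)-4-benzyl-3-[(benzyloxy)acetyl]oxazolidin-2-one; 10 3,4-bis(benzyloxy)benzaldehyde
Product: 12 (R)-4-benzyl-3-{(2R,3S)-2-(benzyloxy)-3-[3,4-bis(benzyloxy)phenyl]-3-hydroxypropanoyl}oxazolidin-2-one, via dibutylboron Z-enolate 11 (not isolated)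
Conditions: Bu2BOTf, Et3N, CH2Cl2, −78 → 0 °C; then 10, −78 → 0 °C; pH 7 buffer, MeOH, 30% H2O2, 0 °C
Reagents that add atoms: none
Why: Evans syn-aldol reaction: the Z boron enolate reacts through a closed chair transition state on the face away from the auxiliary's benzyl group, so both new stereocenters (2R,3S, syn) are set by the auxiliary.

Step 6
Reactants: 12 the syn-aldol imide
Product: 13 (1S,2S)-2-(benzyloxy)-1-[3,4-bis(benzyloxy)phenyl]propane-1,3-diol
Conditions: LiBH4, MeOH (2 equiv), THF, 0 °C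
Reagents that add atoms: none
Why: Reductive cleavage of the N-acyl oxazolidinone by LiBH4 should give the primary alcohol and release the auxiliary without touching either stereocenter.

Step 7
Reactants: 13 (1S,2S)-2-(benzyloxy)-1-[3,4-bis(benzyloxy)phenyl]propane-1,3-diol
Product: 14 (1S,2R)-2-(benzyloxy)-1-[3,4-bis(benzyloxy)phenyl]-3-bromopropan-1-ol
Conditions: PPh3, CBr4, 2,6-lutidine, CH2Cl2, −20 → 0 °C
Reagents that add atoms: carbon tetrabromide, BrC(Br)(Br)Br
Why: Appel reaction: the bulky bromophosphonium reagent should activate the unhindered primary hydroxyl faster than the flanked secondary benzylic one, and the lutidine buffer suppresses acid-promoted ionisation of the benzylic alcohol.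

Step 8
Reactants: 14 (1S,2R)-2-(benzyloxy)-1-[3,4-bis(benzyloxy)phenyl]-3-bromopropan-1-ol; 6 2,3-bis(benzyloxy)-5-bromo-6-fluorophenol
Product: 15 (1R,2R)-2-(benzyloxy)-1-[3,4-bis(benzyloxy)phenyl]-3-bromopropyl 2,3-bis(benzyloxy)-5-bromo-6-fluorophenyl ether
Conditions: PPh3, DIAD, THF (concentrated), 0 °C → rt
Reagents that add atoms: none
Why: Mitsunobu etherification: the acidic phenol should displace the oxyphosphonium group by SN2 with inversion at the benzylic carbon (1S → 1R, the future mesquitol C2), the β-benzyloxy group disfavouring ionisation.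

Step 9
Reactants: 16 (+)-catechin
Product: 17 (2R,3S)-5,7-bis(benzyloxy)-2-[3,4-bis(benzyloxy)phenyl]chroman-3-ol
Conditions: BnBr, K2CO3, DMF, 0 °C → rt
Reagents that add atoms: benzyl bromide, BrCc1ccccc1
Why: Williamson etherification with a carbonate base benzylates the four phenols and leaves the aliphatic 3-OH, as is established for catechin.

Step 10
Reactants: 17 the tetra-O-benzyl catechin
Product: 18 (2R,3S)-3,5,7-tris(benzyloxy)-2-[3,4-bis(benzyloxy)phenyl]chromane
Conditions: NaH, BnBr, DMF, 0 °C → rt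
Reagents that add atoms: benzyl bromide, BrCc1ccccc1
Why: Williamson etherification of the secondary alkoxide; with no free phenol left the flavan is stable to NaH and C2/C3 are untouched.

Step 11
Reactants: 18 the penta-O-benzyl catechin
Product: 19 (2R,3S)-3,5,7-tris(benzyloxy)-2-[3,4-bis(benzyloxy)phenyl]-8-bromochromane
Conditions: NBS (1.0 equiv), CH2Cl2, −78 °C → rt
Reagents that add atoms: N-bromosuccinimide, O=C1CCC(=O)N1Br
Why: Electrophilic bromination of the phloroglucinol-type ring A occurs at C8 before C6, the established site selectivity for 5,7-di-O-alkyl catechins.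

Step 12
Reactants: 15 the bromofluoroaryl ether with the primary bromide
Product: 20 (1R,2R)-2-(benzyloxy)-1-[3,4-bis(benzyloxy)phenyl]-3-chloropropyl 2,3-bis(benzyloxy)-5-bromo-6-fluorophenyl ether
Conditions: LiCl (10 equiv), DMF, 70 °C
Reagents that add atoms: lithium chloride, [Li+].[Cl-]
Why: Halide exchange of the Finkelstein type: chloride, a strong nucleophile in DMF, should displace the primary bromide by SN2 and the excess of LiCl drives the exchange to completion, the unactivated aryl fluoride and aryl bromide being inert and the two stereocenters not involved; the primary chloride, unlike the bromide, tolerates t-BuLi at −78 °C, which is why it serves the first annulation.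

Step 13
Reactants: 19 the 8-bromo catechin ether; 20 the bromofluoroaryl ether with the primary chloride
Product: 25 deca-O-benzyl mesquitol-(5→8)-catechin, via 8-lithiocatechin ether 21 (not isolated), via chloro-tethered 2-fluoroaryllithium 22 (not isolated), via chloro-tethered aryne 23 (not isolated), via chloro-tethered 2-lithiobiaryl 24 (not isolated)
Conditions: 19 (3 equiv), t-BuLi (6 equiv), THF, −78 °C; separately 20 (1.0 equiv), t-BuLi (2.0 equiv), THF, −78 °C; the cold solution of 22 added slowly to 21 at −40 °C, then → rt; aq NH4Cl (unreacted 21 returns as 18)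
Reagents that add atoms: none
Why: Proposed new method: Br/Li exchange on the aryl bromide of 20 with two equivalents of t-BuLi (the second destroys the t-BuBr formed, so that no alkyl bromide stays beside the excess nucleophile, and the primary chloride is not exchanged at −78 °C) gives 22, which on warming loses LiF to aryne 23; the 2,6-dialkoxyaryllithium 21 should add to the aryne carbon remote from the C8a ether oxygen (C5), and the C4a carbanion of 24 then displaces the tethered primary chloride on warming to rt (6-exo-tet), the closest known reaction types being the arylation of arynes by aryllithiums with electrophilic quench of the 2-metallobiaryl and the Parham cyclialkylation of an aryllithium onto a tethered primary halide; no stereocenter is formed, and C2 and C3 come unchanged from 20.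

Step 14
Reactants: 25 deca-O-benzyl mesquitol-(5→8)-catechin
Product: 26 6-bromo derivative of 25 (bromine at C6 of the catechin unit)
Conditions: NBS (1.0 equiv), CH2Cl2, −78 → 0 °C
Reagents that add atoms: N-bromosuccinimide, O=C1CCC(=O)N1Br
Why: Electrophilic bromination: catechin C6 is the only remaining position activated by three oxygen substituents (ortho, ortho, para) and should react well before mesquitol C6–H (two activating oxygens) or the catechol rings.

Step 15
Reactants: 26 the 6-bromo dimer; 15 the bromofluoroaryl ether with the primary bromide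
Product: 31 pentadeca-O-benzyl ether of the target, via 6-lithio dimer 27 (not isolated), via bromo-tethered 2-fluoroaryllithium 28 (not isolated), via bromo-tethered aryne 29 (not isolated), via bromo-tethered 2-lithiobiaryl 30 (not isolated)
Conditions: 26 (1.5 equiv), t-BuLi (3 equiv), THF, −78 °C; separately 15 (1.0 equiv), n-BuLi (1.05 equiv), THF/Et2O, −100 °C; the cold solution of 28 added slowly to 27 at −40 °C, then → rt; aq NH4Cl (unreacted 27 returns as 25)
Reagents that add atoms: none
Why: Proposed new method: Br/Li exchange at −100 °C turns 15 into the 2-fluoroaryllithium 28 without touching the primary bromide, and on warming 28 loses LiF to aryne 29 (triple bond C4a≡C5 of the future ring A), to which the 2,6-dialkoxyaryllithium 27 adds to give 30, whose carbanion at C4a is joined through C8a, O1, C2 and C3 to the CH2Br group and displaces bromide. The closest known reaction types are the arylation of arynes by aryllithium or aryl Grignard reagents with electrophilic capture of the 2-metallobiaryl (used for hindered biaryls) and the Parham cyclialkylation of an aryllithium onto a tethered primary bromide; new is their union, with the electrophile tethered through O1 so that the capture closes a ring. The pyran ring closes by 6-exo-tet SN2 attack of the sp2 carbanion at C4a on C4 (bond C4a–C4), and it is the only ring formed. No stereocenter is created: C2 and C3 arrive with their configuration from 15 and should not be deprotonated at these temperatures, and the new C5–C6 biaryl axis is left uncontrolled. The step needs addition at C5 and not at C4a, which is secured by the ether oxygen O1 on C8a beside the triple bond: its inductive effect stabilises the developing carbanion at the neighbouring C4a and distorts the aryne so that the remote carbon C5 is the electrophilic and also the less hindered end. It also needs the aryllithiums to spare the primary bromide until 30 has formed, which the low exchange temperature, the slow addition of 28 to an excess of the hindered nucleophile 27 and the far higher rate of the intramolecular six-ring closure (the reason for keeping the bromide here) should secure.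

Step 16
Reactants: 31 the pentadeca-O-benzyl ether
Product: 32 CNP0171327.1
Conditions: H2 (1 atm), Pd(OH)2 on carbon, THF/MeOH, rt; filtration and concentration under argon
Reagents that add atoms: none
Why: Hydrogenolysis cleaves all fifteen benzyl ethers (phenolic and secondary alkyl) under neutral conditions that leave the chroman C–O bonds and every stereocenter untouched.

**Compound list**

1 | 4-fluorocatechol | Oc1ccc(F)cc1O | starting material
2 | 1,2-bis(benzyloxy)-4-fluorobenzene | Fc1ccc(OCc2ccccc2)c(OCc2ccccc2)c1 | intermediate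
3 | 1,2-bis(benzyloxy)-4-bromo-5-fluorobenzene | Fc1cc(OCc2ccccc2)c(OCc2ccccc2)cc1Br | intermediate
4 | [2,3-bis(benzyloxy)-5-bromo-6-fluorophenyl]lithium | [Li]c1c(F)c(Br)cc(OCc2ccccc2)c1OCc1ccccc1 | intermediate (not isolated)
5 | dimethyl [2,3-bis(benzyloxy)-5-bromo-6-fluorophenyl]boronate | COB(OC)c1c(F)c(Br)cc(OCc2ccccc2)c1OCc1ccccc1 | intermediate (not isolated)
6 | 2,3-bis(benzyloxy)-5-bromo-6-fluorophenol | Oc1c(F)c(Br)cc(OCc2ccccc2)c1OCc1ccccc1 | intermediate
7 | (R)-4-benzyloxazolidin-2-one | O=C1N[C@H](Cc2ccccc2)CO1 | starting material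
8 | (benzyloxy)acetyl chloride | O=C(Cl)COCc1ccccc1 | starting material
9 | (R)-4-benzyl-3-[(benzyloxy)acetyl]oxazolidin-2-one | O=C(COCc1ccccc1)N1C(=O)OC[C@H]1Cc1ccccc1 | intermediate
10 | 3,4-bis(benzyloxy)benzaldehyde | O=Cc1ccc(OCc2ccccc2)c(OCc2ccccc2)c1 | starting material
11 | dibutylboron Z-enolate of 9 | CCCCB(CCCC)O/C(=C\OCc1ccccc1)N1C(=O)OC[C@H]1Cc1ccccc1 | intermediate (not isolated)
12 | (R)-4-benzyl-3-{(2R,3S)-2-(benzyloxy)-3-[3,4-bis(benzyloxy)phenyl]-3-hydroxypropanoyl}oxazolidin-2-one | O=C(N1C(=O)OC[C@H]1Cc1ccccc1)[C@H](OCc1ccccc1)[C@@H](O)c1ccc(OCc2ccccc2)c(OCc2ccccc2)c1 | intermediate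
13 | (1S,2S)-2-(benzyloxy)-1-[3,4-bis(benzyloxy)phenyl]propane-1,3-diol | OC[C@H](OCc1ccccc1)[C@@H](O)c1ccc(OCc2ccccc2)c(OCc2ccccc2)c1 | intermediate
14 | (1S,2R)-2-(benzyloxy)-1-[3,4-bis(benzyloxy)phenyl]-3-bromopropan-1-ol | BrC[C@H](OCc1ccccc1)[C@@H](O)c1ccc(OCc2ccccc2)c(OCc2ccccc2)c1 | intermediate
15 | (1R,2R)-2-(benzyloxy)-1-[3,4-bis(benzyloxy)phenyl]-3-bromopropyl 2,3-bis(benzyloxy)-5-bromo-6-fluorophenyl ether | BrC[C@H](OCc1ccccc1)[C@H](Oc1c(F)c(Br)cc(OCc2ccccc2)c1OCc1ccccc1)c1ccc(OCc2ccccc2)c(OCc2ccccc2)c1 | intermediate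
16 | (+)-catechin, (2R,3S)-2-(3,4-dihydroxyphenyl)chromane-3,5,7-triol | Oc1cc(O)c2c(c1)O[C@H](c1ccc(O)c(O)c1)[C@@H](O)C2 | starting material
17 | (2R,3S)-5,7-bis(benzyloxy)-2-[3,4-bis(benzyloxy)phenyl]chroman-3-ol | c1c(OCc8ccccc8)c2c(cc1OCc8ccccc8)O[C@H](c1ccc(OCc8ccccc8)c(OCc8ccccc8)c1)[C@@H](O)C2 | intermediate
18 | (2R,3S)-3,5,7-tris(benzyloxy)-2-[3,4-bis(benzyloxy)phenyl]chromane | c1c(OCc8ccccc8)c2c(cc1OCc8ccccc8)O[C@H](c1ccc(OCc8ccccc8)c(OCc8ccccc8)c1)[C@@H](OCc8ccccc8)C2 | intermediate
19 | (2R,3S)-3,5,7-tris(benzyloxy)-2-[3,4-bis(benzyloxy)phenyl]-8-bromochromane | c1c(OCc8ccccc8)c2c(c(Br)c1OCc8ccccc8)O[C@H](c1ccc(OCc8ccccc8)c(OCc8ccccc8)c1)[C@@H](OCc8ccccc8)C2 | intermediate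
20 | (1R,2R)-2-(benzyloxy)-1-[3,4-bis(benzyloxy)phenyl]-3-chloropropyl 2,3-bis(benzyloxy)-5-bromo-6-fluorophenyl ether | ClC[C@H](OCc1ccccc1)[C@H](Oc1c(F)c(Br)cc(OCc2ccccc2)c1OCc1ccccc1)c1ccc(OCc2ccccc2)c(OCc2ccccc2)c1 | intermediate
21 | 8-lithio analogue of 19 | c1c(OCc8ccccc8)c2c(c([Li])c1OCc8ccccc8)O[C@H](c1ccc(OCc8ccccc8)c(OCc8ccccc8)c1)[C@@H](OCc8ccccc8)C2 | intermediate (not isolated)
22 | 2-fluoroaryllithium from 20 (lithium in place of the aryl bromine, primary chloride kept) | ClC[C@H](OCc1ccccc1)[C@H](Oc1c(F)c([Li])cc(OCc2ccccc2)c1OCc1ccccc1)c1ccc(OCc2ccccc2)c(OCc2ccccc2)c1 | intermediate (not isolated)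
23 | aryne from 22 (triple bond between the former C–F and C–Li carbons, primary chloride kept) | ClC[C@H](OCc1ccccc1)[C@H](OC1=C(OCc2ccccc2)C(OCc2ccccc2)=CC#C1)c1ccc(OCc2ccccc2)c(OCc2ccccc2)c1 | intermediate (not isolated)
24 | 18 carrying at C8 the 4,5-bis(benzyloxy)-3-{[(1R,2R)-2-(benzyloxy)-1-[3,4-bis(benzyloxy)phenyl]-3-chloropropyl]oxy}-2-lithiophenyl group | c1c(OCc8ccccc8)c2c(c(-c6c([Li])c(O[C@H](c7ccc(OCc8ccccc8)c(OCc8ccccc8)c7)[C@@H](OCc8ccccc8)CCl)c(OCc8ccccc8)c(OCc8ccccc8)c6)c1OCc8ccccc8)O[C@H](c1ccc(OCc8ccccc8)c(OCc8ccccc8)c1)[C@@H](OCc8ccccc8)C2 | intermediate (not isolated)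
25 | deca-O-benzyl mesquitol-(5→8)-catechin: 18 carrying at C8 the (2R,3S)-3,7,8-tris(benzyloxy)-2-[3,4-bis(benzyloxy)phenyl]chroman-5-yl group | c1c(OCc8ccccc8)c2c(c(-c6cc(OCc8ccccc8)c(OCc8ccccc8)c7c6C[C@H](OCc8ccccc8)[C@@H](c6ccc(OCc8ccccc8)c(OCc8ccccc8)c6)O7)c1OCc8ccccc8)O[C@H](c1ccc(OCc8ccccc8)c(OCc8ccccc8)c1)[C@@H](OCc8ccccc8)C2 | intermediate
26 | 25 with bromine at C6 of the catechin unit | Brc1c(OCc8ccccc8)c2c(c(-c6cc(OCc8ccccc8)c(OCc8ccccc8)c7c6C[C@H](OCc8ccccc8)[C@@H](c6ccc(OCc8ccccc8)c(OCc8ccccc8)c6)O7)c1OCc8ccccc8)O[C@H](c1ccc(OCc8ccccc8)c(OCc8ccccc8)c1)[C@@H](OCc8ccccc8)C2 | intermediate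
27 | 25 with lithium at C6 of the catechin unit | [Li]c1c(OCc8ccccc8)c2c(c(-c6cc(OCc8ccccc8)c(OCc8ccccc8)c7c6C[C@H](OCc8ccccc8)[C@@H](c6ccc(OCc8ccccc8)c(OCc8ccccc8)c6)O7)c1OCc8ccccc8)O[C@H](c1ccc(OCc8ccccc8)c(OCc8ccccc8)c1)[C@@H](OCc8ccccc8)C2 | intermediate (not isolated)
28 | 2-fluoroaryllithium from 15 (lithium in place of the aryl bromine, primary bromide kept) | BrC[C@H](OCc1ccccc1)[C@H](Oc1c(F)c([Li])cc(OCc2ccccc2)c1OCc1ccccc1)c1ccc(OCc2ccccc2)c(OCc2ccccc2)c1 | intermediate (not isolated)
29 | aryne from 28 (triple bond between the former C–F and C–Li carbons, primary bromide kept) | BrC[C@H](OCc1ccccc1)[C@H](OC1=C(OCc2ccccc2)C(OCc2ccccc2)=CC#C1)c1ccc(OCc2ccccc2)c(OCc2ccccc2)c1 | intermediate (not isolated)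
30 | 25 carrying at catechin C6 the 4,5-bis(benzyloxy)-3-{[(1R,2R)-2-(benzyloxy)-1-[3,4-bis(benzyloxy)phenyl]-3-bromopropyl]oxy}-2-lithiophenyl group | c1(-c6c([Li])c(O[C@H](c7ccc(OCc8ccccc8)c(OCc8ccccc8)c7)[C@@H](OCc8ccccc8)CBr)c(OCc8ccccc8)c(OCc8ccccc8)c6)c(OCc8ccccc8)c2c(c(-c6cc(OCc8ccccc8)c(OCc8ccccc8)c7c6C[C@H](OCc8ccccc8)[C@@H](c6ccc(OCc8ccccc8)c(OCc8ccccc8)c6)O7)c1OCc8ccccc8)O[C@H](c1ccc(OCc8ccccc8)c(OCc8ccccc8)c1)[C@@H](OCc8ccccc8)C2 | intermediate (not isolated)
31 | pentadeca-O-benzyl ether of the target: 18 carrying at C6 and at C8 the (2R,3S)-3,7,8-tris(benzyloxy)-2-[3,4-bis(benzyloxy)phenyl]chroman-5-yl group | c1(-c6cc(OCc8ccccc8)c(OCc8ccccc8)c7c6C[C@H](OCc8ccccc8)[C@@H](c6ccc(OCc8ccccc8)c(OCc8ccccc8)c6)O7)c(OCc8ccccc8)c2c(c(-c6cc(OCc8ccccc8)c(OCc8ccccc8)c7c6C[C@H](OCc8ccccc8)[C@@H](c6ccc(OCc8ccccc8)c(OCc8ccccc8)c6)O7)c1OCc8ccccc8)O[C@H](c1ccc(OCc8ccccc8)c(OCc8ccccc8)c1)[C@@H](OCc8ccccc8)C2 | intermediate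
32 | CNP0171327.1: (2R,3S)-2-(3,4-dihydroxyphenyl)-6,8-bis[(2R,3S)-2-(3,4-dihydroxyphenyl)-3,7,8-trihydroxychroman-5-yl]chromane-3,5,7-triol | Oc1ccc([C@H]2Oc3c(O)c(O)cc(-c4c(O)c5c(c(-c6cc(O)c(O)c7c6C[C@H](O)[C@@H](c6ccc(O)c(O)c6)O7)c4O)O[C@H](c4ccc(O)c(O)c4)[C@@H](O)C5)c3C[C@@H]2O)cc1O | target

**Step count and risks**

Total step count: 16. Longest linear sequence: 10 steps (steps 4, 5, 6, 7, 8, 12, 13, 14, 15, 16).

Steps most likely to fail:

1. Step 15 (Proposed new method). What may go wrong: before the ring closes, the 2-lithiobiaryl may be quenched by proton transfer from benzylic ether positions; the aryllithiums may attack the primary bromide; or self-addition of 28 to 29 may outrun the hindered nucleophile. Fallback, decoupled into two known reactions, setting out from 26 and 15: 27 (from 26 and t-BuLi) is transmetalated with MgBr2·OEt2 to the arylmagnesium bromide F1. Separately, 15 is converted by Br/Mg exchange (i-PrMgCl·LiCl, THF, −20 °C) into the bromo-tethered 2-fluoroarylmagnesium chloride F2. The mixture of the two is warmed (rt → 50 °C) so that F2 releases aryne 29 and the Grignard reagent adds to it (known arylation of an aryne by an aryl Grignard reagent). The resulting 2-biarylmagnesium bromide F3 does not alkylate itself with the primary bromide and is quenched with BrCl2C–CCl2Br to the isolable 2-bromobiaryl F4. A separate Parham cyclialkylation (n-BuLi, THF/Et2O, −100 °C → rt) then regenerates 30 by Br/Li exchange in the absence of any other organometallic, and the route is rejoined at 31.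

2. Step 13 (Proposed new method). What may go wrong: slow ring closure onto the primary chloride leaves the 2-lithiobiaryl open to proton transfer from benzylic ether positions, and self-addition of 22 to 23 may compete with capture by 21. Fallback, setting out from 19 and 20: 21 (from 19 and t-BuLi) is transmetalated (MgBr2·OEt2) to the arylmagnesium bromide F5. It is combined with the chloro-tethered 2-fluoroarylmagnesium chloride F6 (made from 20 with i-PrMgCl·LiCl, THF, −20 °C) and warmed to give, through aryne 23, the 2-biarylmagnesium bromide F7, which is quenched with BrCl2C–CCl2Br to the 2-bromobiaryl F8. Parham cyclialkylation of the isolated bromide (t-BuLi, 2 equiv, THF, −78 °C → rt) passes through 24 and rejoins the route at 25.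

3. Step 8. What may go wrong: ionisation of the electron-rich benzylic oxyphosphonium ion (loss of configuration at C1, elimination) and slow attack by the doubly ortho-substituted phenol. Fallback, forming the same C–O bond by base-mediated SN2 opening of a trans-epoxide at its benzylic carbon, setting out from 10 and 6: a Horner–Wadsworth–Emmons reaction of 10 (triethyl phosphonoacetate, NaH, THF) gives ethyl (E)-3-[3,4-bis(benzyloxy)phenyl]acrylate F9. Reduction with i-Bu2AlH gives (E)-3-[3,4-bis(benzyloxy)phenyl]prop-2-en-1-ol F10. Sharpless asymmetric epoxidation (Ti(OiPr)4, L-(+)-diethyl tartrate, t-BuOOH, 4 Å sieves, CH2Cl2, −20 °C) gives [(2S,3S)-3-[3,4-bis(benzyloxy)phenyl]oxiran-2-yl]methanol F11. The sodium phenoxide of 6 (NaOH, H2O/dioxane, 70 °C) opens the epoxide at the benzylic carbon with inversion to (2S,3R)-3-[2,3-bis(benzyloxy)-5-bromo-6-fluorophenoxy]-3-[3,4-bis(benzyloxy)phenyl]propane-1,2-diol F12. A primary-selective Appel reaction (PPh3, CBr4) gives (2R,3R)-3-[2,3-bis(benzyloxy)-5-bromo-6-fluorophenoxy]-3-[3,4-bis(benzyloxy)phenyl]-1-bromopropan-2-ol F13. Benzylation of the secondary hydroxyl under neutral conditions (2-benzyloxy-1-methylpyridinium triflate, MgO, PhCF3, 85 °C) rejoins the route at 15.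

**Further compounds**

F1 | step 15 | arylmagnesium bromide of 27 (MgBr at catechin C6) | Br[Mg]c1c(OCc8ccccc8)c2c(c(-c6cc(OCc8ccccc8)c(OCc8ccccc8)c7c6C[C@H](OCc8ccccc8)[C@@H](c6ccc(OCc8ccccc8)c(OCc8ccccc8)c6)O7)c1OCc8ccccc8)O[C@H](c1ccc(OCc8ccccc8)c(OCc8ccccc8)c1)[C@@H](OCc8ccccc8)C2
F2 | step 15 | bromo-tethered 2-fluoroarylmagnesium chloride from 15 (MgCl in place of the aryl bromine) | BrC[C@H](OCc1ccccc1)[C@H](Oc1c(F)c([Mg]Cl)cc(OCc2ccccc2)c1OCc1ccccc1)c1ccc(OCc2ccccc2)c(OCc2ccccc2)c1
F3 | step 15 | 2-biarylmagnesium bromide (30 with MgBr in place of Li) | c1(-c6c([Mg]Br)c(O[C@H](c7ccc(OCc8ccccc8)c(OCc8ccccc8)c7)[C@@H](OCc8ccccc8)CBr)c(OCc8ccccc8)c(OCc8ccccc8)c6)c(OCc8ccccc8)c2c(c(-c6cc(OCc8ccccc8)c(OCc8ccccc8)c7c6C[C@H](OCc8ccccc8)[C@@H](c6ccc(OCc8ccccc8)c(OCc8ccccc8)c6)O7)c1OCc8ccccc8)O[C@H](c1ccc(OCc8ccccc8)c(OCc8ccccc8)c1)[C@@H](OCc8ccccc8)C2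
F4 | step 15 | 2-bromobiaryl (30 with Br in place of Li) | c1(-c6c(Br)c(O[C@H](c7ccc(OCc8ccccc8)c(OCc8ccccc8)c7)[C@@H](OCc8ccccc8)CBr)c(OCc8ccccc8)c(OCc8ccccc8)c6)c(OCc8ccccc8)c2c(c(-c6cc(OCc8ccccc8)c(OCc8ccccc8)c7c6C[C@H](OCc8ccccc8)[C@@H](c6ccc(OCc8ccccc8)c(OCc8ccccc8)c6)O7)c1OCc8ccccc8)O[C@H](c1ccc(OCc8ccccc8)c(OCc8ccccc8)c1)[C@@H](OCc8ccccc8)C2
F5 | step 13 | arylmagnesium bromide of 21 (MgBr at catechin C8) | c1c(OCc8ccccc8)c2c(c([Mg]Br)c1OCc8ccccc8)O[C@H](c1ccc(OCc8ccccc8)c(OCc8ccccc8)c1)[C@@H](OCc8ccccc8)C2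
F6 | step 13 | chloro-tethered 2-fluoroarylmagnesium chloride from 20 (MgCl in place of the aryl bromine) | ClC[C@H](OCc1ccccc1)[C@H](Oc1c(F)c([Mg]Cl)cc(OCc2ccccc2)c1OCc1ccccc1)c1ccc(OCc2ccccc2)c(OCc2ccccc2)c1
F7 | step 13 | 2-biarylmagnesium bromide (24 with MgBr in place of Li) | c1c(OCc8ccccc8)c2c(c(-c6c([Mg]Br)c(O[C@H](c7ccc(OCc8ccccc8)c(OCc8ccccc8)c7)[C@@H](OCc8ccccc8)CCl)c(OCc8ccccc8)c(OCc8ccccc8)c6)c1OCc8ccccc8)O[C@H](c1ccc(OCc8ccccc8)c(OCc8ccccc8)c1)[C@@H](OCc8ccccc8)C2
F8 | step 13 | 2-bromobiaryl (24 with Br in place of Li) | c1c(OCc8ccccc8)c2c(c(-c6c(Br)c(O[C@H](c7ccc(OCc8ccccc8)c(OCc8ccccc8)c7)[C@@H](OCc8ccccc8)CCl)c(OCc8ccccc8)c(OCc8ccccc8)c6)c1OCc8ccccc8)O[C@H](c1ccc(OCc8ccccc8)c(OCc8ccccc8)c1)[C@@H](OCc8ccccc8)C2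
F9 | step 8 | ethyl (E)-3-[3,4-bis(benzyloxy)phenyl]acrylate | CCOC(=O)/C=C/c1ccc(OCc2ccccc2)c(OCc2ccccc2)c1
F10 | step 8 | (E)-3-[3,4-bis(benzyloxy)phenyl]prop-2-en-1-ol | OC/C=C/c1ccc(OCc2ccccc2)c(OCc2ccccc2)c1
F11 | step 8 | [(2S,3S)-3-[3,4-bis(benzyloxy)phenyl]oxiran-2-yl]methanol | OC[C@@H]1O[C@H]1c1ccc(OCc2ccccc2)c(OCc2ccccc2)c1
F12 | step 8 | (2S,3R)-3-[2,3-bis(benzyloxy)-5-bromo-6-fluorophenoxy]-3-[3,4-bis(benzyloxy)phenyl]propane-1,2-diol | OC[C@H](O)[C@H](Oc1c(F)c(Br)cc(OCc2ccccc2)c1OCc1ccccc1)c1ccc(OCc2ccccc2)c(OCc2ccccc2)c1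
F13 | step 8 | (2R,3R)-3-[2,3-bis(benzyloxy)-5-bromo-6-fluorophenoxy]-3-[3,4-bis(benzyloxy)phenyl]-1-bromopropan-2-ol | BrC[C@H](O)[C@H](Oc1c(F)c(Br)cc(OCc2ccccc2)c1OCc1ccccc1)c1ccc(OCc2ccccc2)c(OCc2ccccc2)c1
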